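**Plan**
- Retrosynthesis: the two O-methyl groups come off first (dihydroxyquinone 12). The quinone ring is then cut at both C(=O)–C(indolyl) bonds into two identical ethyl 3-(indol-3-yl)-2-oxopropanoates 10.
- Enabling feature: the central six-membered ring is C2-symmetric, and each indolyl-bearing carbon sits between an enol carbon and a carbonyl carbon. Its cyclohexane-1,2,4,5-tetraone tautomer is therefore the head-to-tail double Claisen dimer of a three-carbon 2-oxo ester at the same oxidation level, as in the presumed biosynthesis from indolepyruvate.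
- Monomer 10 is cut at the indole C3–CH2 bond (nitrosoalkene alkylation, then deoximation) and at the indole C2–quaternary carbon bond (allylboration of 3-chloroindole).
- Forward: indole → 3-chloroindole → 2-(1,1-dimethylallyl)indole → C3 oximino ester → 2-oxo ester → dimerization closes the only new ring (the quinone) → double O-methylation.
- Stereochemistry: the target has no stereocenter and no stereogenic double bond, so nothing needs to be controlled.

Key step: step 6

Assumption: the C=N geometry of oximes 7 and 9 is left unspecified because it is erased when 8 forms and on deoximation; 10 is drawn as the keto tautomer although the enol is expected to predominate.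

**Step 1**
Reactants: 1 1H-indole
Product: 2 3-chloro-1H-indole
Conditions: NCS, DMF, rt; used at once
Reagents that add atoms: N-chlorosuccinimide, O=C1CCC(=O)N1Cl
Why: Electrophilic aromatic chlorination of indole by NCS is selective for the most nucleophilic position, C3.

**Step 2**
Reactants: 2 3-chloro-1H-indole; 3 3-methylbuta-1,2-diene
Product: 5 2-(2-methylbut-3-en-2-yl)-1H-indole, via B-prenyl-9-BBN 4 (not isolated)
Conditions: 9-BBN (0.5 M in THF), 3, THF, rt; then 2, Et3N, THF, rt; aqueous work-up
Reagents that add atoms: none
Why: Danishefsky-type reverse prenylation, in which 9-BBN hydroborates allene 3 at its terminal CH2 to give allylborane 4, which adds to the C=N of the 3H-indole tautomer of 2 through a six-membered cyclic transition state with allyl transposition so that the quaternary carbon lands on C2, and loss of HCl to Et3N restores the indole.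

**Step 3**
Reactants: 6 ethyl 3-bromo-2-oxopropanoate
Product: 7 ethyl 3-bromo-2-(hydroxyimino)propanoate
Conditions: NH2OH·HCl, CHCl3/MeOH (1:1), rt
Reagents that add atoms: hydroxylamine hydrochloride, Cl.NO
Why: Oxime condensation at the ketone carbonyl, which under these base-free acidic conditions is faster than displacement of the bromide.

**Step 4**
Reactants: 5 2-(2-methylbut-3-en-2-yl)-1H-indole; 7 ethyl 3-bromo-2-(hydroxyimino)propanoate
Product: 9 ethyl 2-(hydroxyimino)-3-[2-(2-methylbut-3-en-2-yl)-1H-indol-3-yl]propanoate, via ethyl 2-nitrosoacrylate 8 (not isolated)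
Conditions: Na2CO3, CH2Cl2, rt, slow addition of 7
Reagents that add atoms: none
Why: Gilchrist nitrosoalkene alkylation, in which Na2CO3 eliminates HBr from 7 to give the transient heterodiene 8 that is captured at the free, nucleophilic C3 of indole 5 (conjugate addition or [4+2] cycloaddition followed by ring opening and rearomatization), while carbonate is too weak to deprotonate the indole N–H.

**Step 5**
Reactants: 9 ethyl 2-(hydroxyimino)-3-[2-(2-methylbut-3-en-2-yl)-1H-indol-3-yl]propanoate
Product: 10 ethyl 3-[2-(2-methylbut-3-en-2-yl)-1H-indol-3-yl]-2-oxopropanoate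
Conditions: aq. TiCl3, NH4OAc, THF/H2O, 0 °C to rt, argon
Reagents that add atoms: water, O
Why: Reductive deoximation of the Timms–Wildsmith type, in which trivalent titanium cleaves the N–O bond to the N–H imine, which hydrolyses in the buffered aqueous medium to the 2-oxo ester without touching the alkene or the indole.

**Step 6**
Reactants: 10 ethyl 3-[2-(2-methylbut-3-en-2-yl)-1H-indol-3-yl]-2-oxopropanoate (two molecules)
Product: 12 2,5-dihydroxy-3,6-bis[2-(2-methylbut-3-en-2-yl)-1H-indol-3-yl]cyclohexa-2,5-diene-1,4-dione, via open-chain Claisen adduct 11 (not isolated)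
Conditions: NaH (1.25 equiv per mole of 10), degassed THF, 0 °C to 65 °C, argon; then 1 M HCl, 0 °C
Reagents that add atoms: none
Why: Proposed new method: the sodium enolate of 10 (carbanion at the indolyl-bearing carbon) should attack the ester carbonyl of a second molecule in an intermolecular Claisen condensation to give triketo ester 11, whose remaining indolylmethyl enolate carbon then attacks the terminal ester carbonyl in a Dieckmann-type closure, and the cyclohexane-1,2,4,5-tetraone so formed tautomerizes at once to the 2,5-dihydroxy-1,4-benzoquinone, set free on acidification. The closest known reaction types are the Fichter self-condensation of aliphatic 2-oxo esters to 2,5-dialkyl-3,6-dihydroxybenzoquinones and the alkoxide-induced acyl transfer of grevillin-type pyrandiones to terphenylquinones; it has not been shown on 3-(indol-3-yl)pyruvates carrying a free N–H and a tertiary C2 substituent, and it mirrors the thioester-based dimerization of indolepyruvate in the presumed biosynthesis. The six-membered carbocycle closes in a 6-(enolendo)-exo-trig mode, the enolate carbon adding to the exocyclic ester C=O at the other end of the six-carbon chain. No stereocenter is formed. The step needs C- over O-acylation and Claisen over aldol chemistry: full enolization by NaH leaves no ketone electrophile, O-acyl, N-acyl and aldol adducts form reversibly under the ethoxide released, and only the double C-acylation ends in the twofold vinylogous carboxylate dianion of 12, which acts as the thermodynamic sink. Head-to-tail regiochemistry is inherent, because each monomer offers a single nucleophilic carbon and a single acyl donor.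

**Step 7**
Reactants: 12 2,5-dihydroxy-3,6-bis[2-(2-methylbut-3-en-2-yl)-1H-indol-3-yl]cyclohexa-2,5-diene-1,4-dione
Product: 13 2,5-dimethoxy-3,6-bis[2-(2-methylbut-3-en-2-yl)-1H-indol-3-yl]cyclohexa-2,5-diene-1,4-dione
Conditions: TMSCHN2 (2 M in hexanes), MeOH/toluene, 0 °C to rt
Reagents that add atoms: trimethylsilyldiazomethane, C[Si](C)(C)C=[N+]=[N-]
Why: O-Methylation of a vinylogous carboxylic acid by a diazoalkane, in which the acidic hydroxyquinone O–H groups protonate the diazomethane released from TMSCHN2 and MeOH and are methylated on oxygen, whereas the far less acidic indole N–H groups are not.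

**Compound list**
1 | 1H-indole | c1ccc2[nH]ccc2c1 | starting material
2 | 3-chloro-1H-indole | Clc1c[nH]c2ccccc12 | intermediate
3 | 3-methylbuta-1,2-diene | CC(C)=C=C | starting material
4 | 9-(3-methylbut-2-en-1-yl)-9-borabicyclo[3.3.1]nonane (B-prenyl-9-BBN) | CC(C)=CCB1C2CCCC1CCC2 | intermediate (not isolated)
5 | 2-(2-methylbut-3-en-2-yl)-1H-indole | C=CC(C)(C)c1cc2ccccc2[nH]1 | intermediate
6 | ethyl 3-bromo-2-oxopropanoate | CCOC(=O)C(=O)CBr | starting material
7 | ethyl 3-bromo-2-(hydroxyimino)propanoate (C=N geometry unspecified) | CCOC(=O)C(=NO)CBr | intermediate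
8 | ethyl 2-nitrosoprop-2-enoate (ethyl 2-nitrosoacrylate) | CCOC(=O)C(=C)N=O | intermediate (not isolated)
9 | ethyl 2-(hydroxyimino)-3-[2-(2-methylbut-3-en-2-yl)-1H-indol-3-yl]propanoate (C=N geometry unspecified) | C=CC(C)(C)c1[nH]c2ccccc2c1CC(=NO)C(=O)OCC | intermediate
10 | ethyl 3-[2-(2-methylbut-3-en-2-yl)-1H-indol-3-yl]-2-oxopropanoate | C=CC(C)(C)c1[nH]c2ccccc2c1CC(=O)C(=O)OCC | intermediate
11 | ethyl 3,6-bis[2-(2-methylbut-3-en-2-yl)-1H-indol-3-yl]-2,4,5-trioxohexanoate (enolized at C3, no fixed configuration) | CCOC(=O)C(=O)C(c1c(C(C)(C)C=C)[nH]c2ccccc12)C(=O)C(=O)Cc1c(C(C)(C)C=C)[nH]c2ccccc12 | intermediate (not isolated)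
12 | 2,5-dihydroxy-3,6-bis[2-(2-methylbut-3-en-2-yl)-1H-indol-3-yl]cyclohexa-2,5-diene-1,4-dione | C=CC(C)(C)c1[nH]c2ccccc2c1C1=C(O)C(=O)C(c2c(C(C)(C)C=C)[nH]c3ccccc23)=C(O)C1=O | intermediate
13 | 2,5-dimethoxy-3,6-bis[2-(2-methylbut-3-en-2-yl)-1H-indol-3-yl]cyclohexa-2,5-diene-1,4-dione | C=CC(C)(C)c1[nH]c2ccccc2c1C1=C(OC)C(=O)C(c2c(C(C)(C)C=C)[nH]c3ccccc23)=C(OC)C1=O | target

**Step count**
Total steps: 7. Longest linear sequence: 6 (steps 1, 2, 4, 5, 6, 7); step 3 is a one-step side branch.

**Steps most likely to fail**

Step 6 (Proposed new method). The dimerization may stall after the first acylation, drain into reversible aldol self-addition followed by lactonization, or lose the electron-rich enolate to oxidative degradation. The fallback uses known quinone chemistry, sets out from 5 and comes back at 12. Acid-promoted conjugate addition of 5 to 2,5-dichloro-1,4-benzoquinone (AcOH, rt) and reoxidation of the adduct hydroquinone with DDQ should give 2,5-dichloro-3-[2-(2-methylbut-3-en-2-yl)-1H-indol-3-yl]cyclohexa-2,5-diene-1,4-dione F1. A second addition of 5 under the same conditions, again followed by DDQ, should give 2,5-dichloro-3,6-bis[2-(2-methylbut-3-en-2-yl)-1H-indol-3-yl]cyclohexa-2,5-diene-1,4-dione F2. NaOH in MeOH/H2O at reflux should then replace both vinylogous acyl chlorides by addition–elimination, and acidification gives 12.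

Step 4. Self-condensation of the short-lived nitrosoalkene may outrun its capture by the hindered 2-tert-alkyl indole, or alkylation may stray to nitrogen. The fallback replaces the nitrosoalkene by a gramine elimination–addition, sets out from 5 and comes back at 10. A Mannich reaction of 5 with dimethylmethylideneammonium iodide (CH2Cl2, rt, basic work-up) should give 1-[2-(2-methylbut-3-en-2-yl)-1H-indol-3-yl]-N,N-dimethylmethanamine F3. Heating F3 with ethyl nitroacetate in toluene under a nitrogen sweep should give racemic ethyl 3-[2-(2-methylbut-3-en-2-yl)-1H-indol-3-yl]-2-nitropropanoate F4 by elimination of the amine and conjugate addition. Aqueous TiCl3 buffered with NH4OAc (McMurry-type Nef reaction) should reduce the nitro group through the oxime stage to the imine, which hydrolyses to 10.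

Step 5. The keto ester may be over-reduced or reductively coupled by the low-valent titanium, or N–O cleavage and imine hydrolysis may remain incomplete. The fallback changes the nitrogen removal from reductive deoximation to a biomimetic transamination, sets out from 9 and comes back at 10. Zn dust in AcOH (rt) should reduce 9 to racemic ethyl 2-amino-3-[2-(2-methylbut-3-en-2-yl)-1H-indol-3-yl]propanoate F5. Condensation with 4-formyl-1-methylpyridinium benzenesulfonate (CH2Cl2/DMF, rt) should give the aldimine 4-[({1-ethoxy-3-[2-(2-methylbut-3-en-2-yl)-1H-indol-3-yl]-1-oxopropan-2-yl}imino)methyl]-1-methylpyridinium benzenesulfonate F6. DBU should shift the proton to give the ketimine 4-[({1-ethoxy-3-[2-(2-methylbut-3-en-2-yl)-1H-indol-3-yl]-1-oxopropan-2-ylidene}amino)methyl]-1-methylpyridinium benzenesulfonate F7, and aqueous oxalic acid hydrolyses F7 to 10.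

**Further compounds**
F1 | step 6 | 2,5-dichloro-3-[2-(2-methylbut-3-en-2-yl)-1H-indol-3-yl]cyclohexa-2,5-diene-1,4-dione | C=CC(C)(C)c1[nH]c2ccccc2c1C1=C(Cl)C(=O)C=C(Cl)C1=O
F2 | step 6 | 2,5-dichloro-3,6-bis[2-(2-methylbut-3-en-2-yl)-1H-indol-3-yl]cyclohexa-2,5-diene-1,4-dione | C=CC(C)(C)c1[nH]c2ccccc2c1C1=C(Cl)C(=O)C(c2c(C(C)(C)C=C)[nH]c3ccccc23)=C(Cl)C1=O
F3 | step 4 | 1-[2-(2-methylbut-3-en-2-yl)-1H-indol-3-yl]-N,N-dimethylmethanamine | C=CC(C)(C)c1[nH]c2ccccc2c1CN(C)C
F4 | step 4 | ethyl 3-[2-(2-methylbut-3-en-2-yl)-1H-indol-3-yl]-2-nitropropanoate (racemic) | C=CC(C)(C)c1[nH]c2ccccc2c1CC(C(=O)OCC)[N+](=O)[O-]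
F5 | step 5 | ethyl 2-amino-3-[2-(2-methylbut-3-en-2-yl)-1H-indol-3-yl]propanoate (racemic) | C=CC(C)(C)c1[nH]c2ccccc2c1CC(N)C(=O)OCC
F6 | step 5 | 4-[({1-ethoxy-3-[2-(2-methylbut-3-en-2-yl)-1H-indol-3-yl]-1-oxopropan-2-yl}imino)methyl]-1-methylpyridinium benzenesulfonate (racemic) | CCOC(=O)C(Cc1c(C(C)(C)C=C)[nH]c2ccccc12)N=Cc1cc[n+](C)cc1.[O-]S(=O)(=O)c1ccccc1
F7 | step 5 | 4-[({1-ethoxy-3-[2-(2-methylbut-3-en-2-yl)-1H-indol-3-yl]-1-oxopropan-2-ylidene}amino)methyl]-1-methylpyridinium benzenesulfonate | CCOC(=O)C(Cc1c(C(C)(C)C=C)[nH]c2ccccc12)=NCc1cc[n+](C)cc1.[O-]S(=O)(=O)c1ccccc1
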